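## The problem

Target 17 is a chroman-4-one whose ring C is fused to a fully oxygenated ring A. Ring A carries methoxy groups at C5, C6 and C7, the ether oxygen O1 at C8a and the acyl carbon C4 at C4a, so only C8 bears hydrogen. Ring B, a 3,4-dimethoxyphenyl group, sits on C2. C2 is the only stereocentre, so no other centre can relay configuration to it, and its (S) sense must come from a catalyst or reagent. That centre is fragile in two ways. It is β to the C4 carbonyl, so base opens ring C by retro-oxa-Michael reaction to the achiral 2'-hydroxychalcone. It is also a benzylic ether of an electron-rich arene, so acid can ionise the C2–O1 bond. Ring closure therefore belongs at the very end and must run near neutrality. Forcing Friedel–Crafts or Fries conditions on an advanced chiral intermediate are unattractive for the same reason, and because the C5 methoxy group next to the carbonyl is the ether most easily cleaved by chelating Lewis acids. The enabling feature is that O1 and C4 sit on the adjacent carbons C8a and C4a. These can be the two ends of an aryne triple bond, and the C5 methoxy group flanking that bond polarises it so that an oxygen nucleophile adds at C8a and the acyl group ends on C4a.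

## Retrosynthesis

**O1–C2 (17 to 15).** Ring C is opened at O1–C2 in the SN2 sense. This gives hydroxy ketone 15, with the C8a phenol as nucleophile and an (R)-configured C2 carbinol as electrophile. The neighbouring cuts are less attractive: oxa-Michael closure of a chalcone starts from an achiral, equilibrating precursor, and aryl C–O coupling at C8a needs a halogen on ring A and a second carbinol. Precursor 15 is acyclic and its one stereocentre is a plain secondary benzylic alcohol. The forward Mitsunobu closure must displace cleanly with inversion at a carbon that could also ionise or eliminate.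

**Unmasking (15 to 14).** The carbinol of 15 is carried as its tert-butyldimethylsilyl ether 14. The silyl group is needed only so that the preceding step sees one nucleophile. It is removed with buffered HF·pyridine, which leaves the β-hydroxy ketone and the phenol alone.

**O1–C8a and C4–C4a (14 to 6 and 10).** Cutting both bonds from ring A to the side chain removes ring A as 3,4,5-trimethoxybenzyne 11, generated from silyl triflate 6, and leaves carboxylic acid 10. Acylation of phenol 1 by Friedel–Crafts or Fries chemistry would put a β-silyloxy, acid-ionisable side chain under strong Lewis acid. An aldol from the ring A acetophenone would need an asymmetric variant that tolerates a free phenol and resists dehydration. The aryne route forms both bonds under fluoride, without acid, and halves the problem into an achiral arene and a small chiral acid. The forward reaction must add carboxylate oxygen at the aryne carbon remote from the methoxy group and transfer the acyl group before the aryl anion is protonated.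

**Aryne precursor (6 to 2 to 1).** Triflate 6 comes from bromophenol 2 by O-silylation, bromine–lithium exchange with retro-Brook shift, and triflation. Bromophenol 2 comes from phenol 1, whose two free positions are equivalent, so bromination has no regiochemical issue.

**Chiral acid (10 to 9 to 8 to 7).** Acid 10 is the saponified silyl ether 9 of hydroxy ester 8. Ester 8 is the product of asymmetric hydrogenation of commercial β-keto ester 7. This is the only stereo-defining event of the route.

## Roads not taken

**Alternative 1:** The cut is the aryl ether bond O1–C8a. Bromo diol A1, (1S,3S)-1-(6-bromo-2,3,4-trimethoxyphenyl)-3-(3,4-dimethoxyphenyl)propane-1,3-diol, would be cyclised with Pd(OAc)2, 2-(di-tert-butylphosphino)-1,1'-binaphthyl and Cs2CO3 to flavan-4-ol A2. Oxidation of A2 would give 17.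
- Merits: the C2–O bond is never broken, so C2 passes through ring closure with retention and without activating an ionisable benzylic carbinol. Only the C2 hydroxyl can reach the bromide through a six-membered ring, so the two hydroxyls need no differentiation.
- Weak points: oxidative addition into an electron-rich, ortho-substituted bromide is slow. The palladium alkoxide of a secondary benzylic alcohol can lose β-hydride, and the free C4 carbinol beside the metal is a second such site. A second carbinol centre is built only to be oxidised away, and ring A must be brought in as a brominated carbonyl compound several steps from 1.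
- Comparison: for the security of C2 during ring closure this road is better than an inversion at a 3,4-dimethoxybenzylic carbon. The chosen plan sets against it a convergent assembly in which ring A receives oxygen and acyl in one regiocontrolled step, one stereocentre instead of two, no final redox step and no β-hydride channel.

**Alternative 2:** The cuts are C2–C3 and C3–C4, with C3 delivered as a methylene unit. Silyloxybenzofuran A3 would be cyclopropanated across its furan C2=C3 bond by a zinc carbenoid from Et2Zn and CH2I2 with a chiral ligand to give cyclopropane A4. Opening the fused bond of A4 would expand the ring to 17.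
- Merits: the benzofuranone precursor is quickly made, the carbonyl appears directly from the silyloxycyclopropane, and the sequence is short on paper.
- Weak points: the double bond is tetrasubstituted, aryl-bearing and part of an aromatic benzofuran, and there is no directing hydroxyl. Enantioselective Simmons–Smith addition to such an olefin has no close counterpart. The C2–H bond is made only in the ring opening, by protonation at a benzylic, oxygen-bearing carbon that can open through a stabilised cation, so the configuration of A4 need not be transmitted.
- Comparison: step count favours this road. The chosen plan sets against it that each of its steps is a known reaction type and that its stereocentre is set by a ketone hydrogenation.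

**Alternative 3:** The cut is C3=C4 at the enol ether level. Diene A5 would be closed with the second-generation Grubbs catalyst, (H2IMes)(PCy3)Cl2Ru=CHPh, to chromene silyl enol ether A6 with loss of ethylene. Hydrolysis of A6 would give 17. The C2 centre would come from an asymmetric allylic etherification, for example with [Ir(cod)Cl]2 and a chiral phosphoramidite.
- Merits: C2 is set catalytically and carried with retention, and no inversion is needed. The step count is comparable to or slightly below that of the chosen plan.
- Weak points: the ether carbon of A5 is allylic and benzylic to an electron-rich arene, so it can ionise, undergo [3,3] shift or suffer ruthenium hydride double-bond migration at the temperatures needed. The metathesis partner is a 1,1-disubstituted silyl enol ether held between two ortho substituents, which calls for such temperatures. The 2-aryl-2H-chromene A6 can open electrocyclically to an ortho-quinone methide, which would erase C2.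
- Comparison: in step count and in avoiding an inversion this road is at least as good. The chosen plan sets against it configurationally robust intermediates: a silyl ether of a saturated carbinol in place of a doubly activated allyl aryl ether.

Key step: step 6

## Route

Assumption: the (S)-configured biaryl diphosphine is taken to give the (R)-carbinol 8, following the general sense of induction for β-keto esters (the descriptor is R because aryl outranks CH2CO2Et). The hand of the ligand is the only variable that fixes C2.

Step 1
Reactants: 1 3,4,5-trimethoxyphenol
Product: 2 2-bromo-3,4,5-trimethoxyphenol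
Conditions: NBS (1.0 equiv), CH2Cl2, −78 °C to 0 °C
Reagents that add atoms: N-bromosuccinimide, O=C1CCC(=O)N1Br
Why: Electrophilic aromatic bromination; the two free ring positions are equivalent and both ortho to the hydroxyl, so one equivalent at low temperature should give the monobromide with no regiochemical question.

Step 2
Reactants: 2 2-bromo-3,4,5-trimethoxyphenol
Product: 6 3,4,5-trimethoxy-2-(trimethylsilyl)phenyl trifluoromethanesulfonate, via O-trimethylsilyl ether 3 (not isolated), via aryllithium 4 (not isolated), via lithium 2-silylphenolate 5 (not isolated)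
Conditions: HMDS, THF, 65 °C, then evaporate; n-BuLi, THF, −100 °C to −78 °C; Tf2O, −100 °C to rt
Reagents that add atoms: hexamethyldisilazane, C[Si](C)(C)N[Si](C)(C)C; trifluoromethanesulfonic anhydride, O=S(=O)(OS(=O)(=O)C(F)(F)F)C(F)(F)F
Why: O-silylation, bromine–lithium exchange, 1,3-retro-Brook shift of silicon from oxygen to the lithiated carbon and O-triflation of the phenolate, the standard one-flask route to 2-silylaryl triflates; the 3-methoxy analogue is made the same way, so the flanking methoxy group should be tolerated.

Step 3
Reactants: 7 ethyl 3-(3,4-dimethoxyphenyl)-3-oxopropanoate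
Product: 8 ethyl (R)-3-(3,4-dimethoxyphenyl)-3-hydroxypropanoate
Conditions: [RuCl(p-cymene)((S)-BINAP)]Cl (0.5 mol %), H2 (30 bar), EtOH, 50 °C
Reagents that add atoms: none
Why: Noyori asymmetric hydrogenation of a β-keto ester; the substrate chelates ruthenium through ketone and ester, and the (S)-ligand should direct hydride to the Si face of the ketone, giving the (R)-carbinol; moderate temperature limits solvolysis of the electron-rich benzylic alcohol.

Step 4
Reactants: 8 ethyl (R)-3-(3,4-dimethoxyphenyl)-3-hydroxypropanoate
Product: 9 ethyl (R)-3-[(tert-butyldimethylsilyl)oxy]-3-(3,4-dimethoxyphenyl)propanoate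
Conditions: TBSCl, imidazole, DMF, rt
Reagents that add atoms: tert-butyldimethylsilyl chloride, CC(C)(C)[Si](C)(C)Cl
Why: Imidazole-promoted silylation of a secondary alcohol; the conditions are too mild for retro-aldol cleavage or dehydration and the stereocentre is not involved.

Step 5
Reactants: 9 ethyl (R)-3-[(tert-butyldimethylsilyl)oxy]-3-(3,4-dimethoxyphenyl)propanoate
Product: 10 (R)-3-[(tert-butyldimethylsilyl)oxy]-3-(3,4-dimethoxyphenyl)propanoic acid
Conditions: LiOH·H2O, THF/H2O, 0 °C to rt; then 1 M HCl to pH 4, 0 °C
Reagents that add atoms: lithium hydroxide, [Li+].[OH-]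
Why: Ester saponification; hydroxide attack at the ester carbonyl should outrun α-deprotonation at this temperature, and the secondary silyl ether is stable to cold aqueous LiOH and to a brief mildly acidic work-up.

Step 6
Reactants: 6 3,4,5-trimethoxy-2-(trimethylsilyl)phenyl trifluoromethanesulfonate; 10 (R)-3-[(tert-butyldimethylsilyl)oxy]-3-(3,4-dimethoxyphenyl)propanoic acid
Product: 14 (R)-3-[(tert-butyldimethylsilyl)oxy]-3-(3,4-dimethoxyphenyl)-1-(6-hydroxy-2,3,4-trimethoxyphenyl)propan-1-one, via 3,4,5-trimethoxybenzyne 11 (not isolated), via ortho-acyloxyaryl anion 12 (not isolated), via benzoxetene alkoxide 13 (not isolated)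
Conditions: CsF (4 equiv), THF, 125 °C (sealed tube); aq NH4Cl
Reagents that add atoms: none
Why: Fluoride attacks silicon in 6 and triflate leaves to give aryne 11, while further CsF turns 10 into its cesium carboxylate, the only nucleophile present because the carbinol is silylated. The carboxylate oxygen adds to the aryne carbon remote from the flanking methoxy group (the future C8a), which puts the developing charge on the carbon next to the inductively withdrawing C–OMe bond (the future C4a); this is the regioselectivity the step needs, and the C5 methoxy group secures it. Aryl anion 12 then attacks its own ester carbonyl (4-exo-trig) to give benzoxetene alkoxide 13, which reopens by C–O cleavage to the ortho-acyl phenoxide, protonated on work-up to 14; O1–C8a and C4–C4a are formed in one operation and no ring of the target is closed. The closest known reaction type is the formal insertion of arynes from 2-(trimethylsilyl)aryl triflates into the C–O bond of carboxylic acids under CsF in hot THF, which gives ortho-hydroxyaryl ketones and follows the usual regiochemistry of 3-methoxybenzyne. The second selectivity needed is acyl transfer ahead of protonation of 12, favoured by the high temperature and by the lack of any proton source once the acid is present as its salt. No stereocentre is created, since the hemiketal carbon of 13 is transient, and the (R)-carbinol β to the carbonyl is untouched as long as the silyl ether holds and the α-methylene group is not deprotonated.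

Step 7
Reactants: 14 (R)-3-[(tert-butyldimethylsilyl)oxy]-3-(3,4-dimethoxyphenyl)-1-(6-hydroxy-2,3,4-trimethoxyphenyl)propan-1-one
Product: 15 (R)-3-(3,4-dimethoxyphenyl)-3-hydroxy-1-(6-hydroxy-2,3,4-trimethoxyphenyl)propan-1-one
Conditions: HF·pyridine, pyridine, THF, 0 °C to rt
Reagents that add atoms: none
Why: Fluoride-mediated cleavage of a secondary silyl ether; the pyridine-buffered medium is neither basic enough for retro-aldol or retro-oxa-Michael reactions nor acidic enough to ionise the benzylic carbinol, so the configuration should be retained.

Step 8
Reactants: 15 (R)-3-(3,4-dimethoxyphenyl)-3-hydroxy-1-(6-hydroxy-2,3,4-trimethoxyphenyl)propan-1-one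
Product: 17 (2S)-5,6,7,3',4'-pentamethoxyflavanone [(S)-2-(3,4-dimethoxyphenyl)-5,6,7-trimethoxychroman-4-one], via alkoxyphosphonium phenoxide 16 (not isolated)
Conditions: PPh3, DIAD (slow addition), THF, 0 °C
Reagents that add atoms: none
Why: Intramolecular Mitsunobu etherification, an established closure of 3-hydroxy-1-(2-hydroxyaryl)propan-1-ones to chroman-4-ones; the phenol protonates the betaine, the carbinol is activated as 16, and the phenoxide displaces Ph3P=O in a 6-exo-tet SN2 step with inversion, turning (R) into (2S). Low temperature and a weakly ionising solvent are chosen to keep the displacement ahead of ionisation and elimination.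

## Compound list

1 | 3,4,5-trimethoxyphenol | COc1cc(O)cc(OC)c1OC | starting material
2 | 2-bromo-3,4,5-trimethoxyphenol | COc1cc(O)c(Br)c(OC)c1OC | intermediate
3 | (2-bromo-3,4,5-trimethoxyphenoxy)trimethylsilane | COc1cc(O[Si](C)(C)C)c(Br)c(OC)c1OC | intermediate (not isolated)
4 | [2,3,4-trimethoxy-6-(trimethylsilyloxy)phenyl]lithium | COc1cc(O[Si](C)(C)C)c([Li])c(OC)c1OC | intermediate (not isolated)
5 | lithium 3,4,5-trimethoxy-2-(trimethylsilyl)phenolate | [Li+].COc1cc([O-])c([Si](C)(C)C)c(OC)c1OC | intermediate (not isolated)
6 | 3,4,5-trimethoxy-2-(trimethylsilyl)phenyl trifluoromethanesulfonate | COc1cc(OS(=O)(=O)C(F)(F)F)c([Si](C)(C)C)c(OC)c1OC | intermediate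
7 | ethyl 3-(3,4-dimethoxyphenyl)-3-oxopropanoate | CCOC(=O)CC(=O)c1ccc(OC)c(OC)c1 | starting material
8 | ethyl (R)-3-(3,4-dimethoxyphenyl)-3-hydroxypropanoate | COc1ccc([C@H](O)CC(=O)OCC)cc1OC | intermediate
9 | ethyl (R)-3-[(tert-butyldimethylsilyl)oxy]-3-(3,4-dimethoxyphenyl)propanoate | COc1ccc([C@H](O[Si](C)(C)C(C)(C)C)CC(=O)OCC)cc1OC | intermediate
10 | (R)-3-[(tert-butyldimethylsilyl)oxy]-3-(3,4-dimethoxyphenyl)propanoic acid | COc1ccc([C@H](O[Si](C)(C)C(C)(C)C)CC(=O)O)cc1OC | intermediate
11 | 3,4,5-trimethoxybenzyne (1,2-didehydro-3,4,5-trimethoxybenzene) | COC1=C(OC)C(OC)=CC#C1 | intermediate (not isolated)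
12 | cesium 2-{[(R)-3-(tert-butyldimethylsilyloxy)-3-(3,4-dimethoxyphenyl)propanoyl]oxy}-4,5,6-trimethoxybenzen-1-ide (anion carbon between the acyloxy and methoxy carbons) | [Cs+].COc1ccc([C@H](O[Si](C)(C)C(C)(C)C)CC(=O)Oc2cc(OC)c(OC)c(OC)[c-]2)cc1OC | intermediate (not isolated)
13 | cesium 2-[(R)-2-(tert-butyldimethylsilyloxy)-2-(3,4-dimethoxyphenyl)ethyl]-3,4,5-trimethoxy-2H-benzoxet-2-olate (hemiketal carbon unassigned, transient) | [Cs+].COc1ccc([C@H](O[Si](C)(C)C(C)(C)C)CC2([O-])Oc3cc(OC)c(OC)c(OC)c32)cc1OC | intermediate (not isolated)
14 | (R)-3-[(tert-butyldimethylsilyl)oxy]-3-(3,4-dimethoxyphenyl)-1-(6-hydroxy-2,3,4-trimethoxyphenyl)propan-1-one | COc1ccc([C@H](O[Si](C)(C)C(C)(C)C)CC(=O)c2c(O)cc(OC)c(OC)c2OC)cc1OC | intermediate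
15 | (R)-3-(3,4-dimethoxyphenyl)-3-hydroxy-1-(6-hydroxy-2,3,4-trimethoxyphenyl)propan-1-one | COc1ccc([C@H](O)CC(=O)c2c(O)cc(OC)c(OC)c2OC)cc1OC | intermediate
16 | 2-[(R)-3-(3,4-dimethoxyphenyl)-3-(triphenylphosphoniooxy)propanoyl]-3,4,5-trimethoxyphenolate (zwitterion) | COc1ccc([C@H](O[P+](c2ccccc2)(c2ccccc2)c2ccccc2)CC(=O)c2c([O-])cc(OC)c(OC)c2OC)cc1OC | intermediate (not isolated)
17 | (2S)-5,6,7,3',4'-pentamethoxyflavanone | COc1ccc([C@@H]2CC(=O)c3c(cc(OC)c(OC)c3OC)O2)cc1OC | target

## Step count and risk

Total: 8 steps. Longest linear sequence: 6 steps (steps 3, 4, 5, 6, 7 and 8, from 7).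

**Step 6 (key step).** Three processes can interfere. Hot fluoride may cleave the silyl ether, after which the free alkoxide fragments by retro-aldol reaction or dehydrates. The product ketone may lose silanolate by E1cB elimination towards the chalcone, and phenoxide re-addition would then give racemic material. The aryl anion may be protonated before acyl transfer, or the product phenoxide arylated by a second aryne. The fallback sets out from bromophenol 2 and acid 10 and returns at 14. The two are esterified (DCC, DMAP, CH2Cl2) to 2-bromo-3,4,5-trimethoxyphenyl (R)-3-[(tert-butyldimethylsilyl)oxy]-3-(3,4-dimethoxyphenyl)propanoate F1. Bromine–lithium exchange with t-BuLi (2 equiv) in THF/Et2O at −100 °C then gives the ortho-lithiated aryl ester F2, the lithium counterpart of 12 with its regiochemistry fixed by the position of bromine. The same 1,3 shift of the acyl group from oxygen to carbon, an anionic Fries-type migration known for ortho-haloaryl esters, delivers 14 without fluoride or heat.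

**Step 8.** The 4'-methoxy group stabilises a benzylic cation, so the activated carbinol may ionise and the displacement lose stereospecificity. The alkoxyphosphonium group β to the ketone may also eliminate to the chalcone. The fallback sets out from 15 and returns at 17, giving up the stereocentre of 15 and setting C2 afresh:
- Acid-catalysed dehydration (p-TsOH, toluene, 80 °C) gives (E)-3-(3,4-dimethoxyphenyl)-1-(6-hydroxy-2,3,4-trimethoxyphenyl)prop-2-en-1-one F3.
- Oxidative cyclisation with catalytic iodine (I2) in DMSO at 130 °C gives 2-(3,4-dimethoxyphenyl)-5,6,7-trimethoxy-4H-chromen-4-one F4.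
- Asymmetric hydrogenation of the flavone with Ru(cod)(2-methylallyl)2 and a chiral N-heterocyclic carbene, generated from a 1,3-bis[1-(1-naphthyl)ethyl]imidazolinium tetrafluoroborate and KOt-Bu, under H2 pressure gives (2S,4S)-2-(3,4-dimethoxyphenyl)-5,6,7-trimethoxychroman-4-ol F5, which is the same compound as A2. The ligand antipode is chosen for the (2S) series.
- Oxidation with Dess–Martin periodinane gives 17.

**Step 1.** The electron-rich phenol may brominate twice or be oxidised to a quinone. The fallback sets out from 1 and returns at 6 without a bromide:
- Carbamoylation with isopropyl isocyanate (Et3N cat., CH2Cl2) gives 3,4,5-trimethoxyphenyl isopropylcarbamate F6.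
- Carbamate-directed ortho-lithiation (TBSOTf and TMEDA to mask the N–H, then n-BuLi, Et2O, −78 °C) and a TMSCl quench give 3,4,5-trimethoxy-2-(trimethylsilyl)phenyl isopropylcarbamate F7.
- Cleavage with Et2NH and DBU in MeCN at 40 °C gives 3,4,5-trimethoxy-2-(trimethylsilyl)phenol F8, which is triflated in the same flask with PhNTf2 to 6.

**Step 3.** Enantioselection for an aroylacetate may be incomplete, and the electron-rich benzylic alcohol may undergo solvolysis in warm ethanol if traces of acid are present. The fallback sets out from 7 and returns at 8 by a biocatalytic route: reduction with an (R)-selective ketoreductase, with NADPH regenerated by isopropanol or glucose and glucose dehydrogenase, in aqueous buffer at 30 °C. No new compound is formed on the way (entry F0).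

**Step 5.** Silanolate may be lost by E1cB elimination to the cinnamate during saponification. The fallback sets out from 8 and returns at 10 by reversing the order:
- Hydroxy ester 8 is saponified first (LiOH, THF/H2O) to (R)-3-(3,4-dimethoxyphenyl)-3-hydroxypropanoic acid F9, which has no β leaving group.
- Bis-silylation (TBSCl, imidazole, DMF) gives tert-butyldimethylsilyl (R)-3-[(tert-butyldimethylsilyl)oxy]-3-(3,4-dimethoxyphenyl)propanoate F10.
- The silyl ester alone is cleaved with K2CO3 in MeOH/THF/H2O to give 10.

## Further compounds

F1 | step 6 | 2-bromo-3,4,5-trimethoxyphenyl (R)-3-[(tert-butyldimethylsilyl)oxy]-3-(3,4-dimethoxyphenyl)propanoate | COc1ccc([C@H](O[Si](C)(C)C(C)(C)C)CC(=O)Oc2cc(OC)c(OC)c(OC)c2Br)cc1OC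
F2 | step 6 | (6-{[(R)-3-(tert-butyldimethylsilyloxy)-3-(3,4-dimethoxyphenyl)propanoyl]oxy}-2,3,4-trimethoxyphenyl)lithium | COc1ccc([C@H](O[Si](C)(C)C(C)(C)C)CC(=O)Oc2cc(OC)c(OC)c(OC)c2[Li])cc1OC
F3 | step 8 | (E)-3-(3,4-dimethoxyphenyl)-1-(6-hydroxy-2,3,4-trimethoxyphenyl)prop-2-en-1-one | COc1ccc(/C=C/C(=O)c2c(O)cc(OC)c(OC)c2OC)cc1OC
F4 | step 8 | 2-(3,4-dimethoxyphenyl)-5,6,7-trimethoxy-4H-chromen-4-one | COc1ccc(-c2cc(=O)c3c(OC)c(OC)c(OC)cc3o2)cc1OC
F5 | step 8 | (2S,4S)-2-(3,4-dimethoxyphenyl)-5,6,7-trimethoxychroman-4-ol | COc1ccc([C@@H]2C[C@H](O)c3c(cc(OC)c(OC)c3OC)O2)cc1OC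
F6 | step 1 | 3,4,5-trimethoxyphenyl isopropylcarbamate | COc1cc(OC(=O)NC(C)C)cc(OC)c1OC
F7 | step 1 | 3,4,5-trimethoxy-2-(trimethylsilyl)phenyl isopropylcarbamate | COc1cc(OC(=O)NC(C)C)c([Si](C)(C)C)c(OC)c1OC
F8 | step 1 | 3,4,5-trimethoxy-2-(trimethylsilyl)phenol | COc1cc(O)c([Si](C)(C)C)c(OC)c1OC
F0 | step 3 | none | none
F9 | step 5 | (R)-3-(3,4-dimethoxyphenyl)-3-hydroxypropanoic acid | COc1ccc([C@H](O)CC(=O)O)cc1OC
F10 | step 5 | tert-butyldimethylsilyl (R)-3-[(tert-butyldimethylsilyl)oxy]-3-(3,4-dimethoxyphenyl)propanoate | COc1ccc([C@H](O[Si](C)(C)C(C)(C)C)CC(=O)O[Si](C)(C)C(C)(C)C)cc1OC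
A1 | alternative 1 | (1S,3S)-1-(6-bromo-2,3,4-trimethoxyphenyl)-3-(3,4-dimethoxyphenyl)propane-1,3-diol | COc1ccc([C@@H](O)C[C@H](O)c2c(Br)cc(OC)c(OC)c2OC)cc1OC
A2 | alternative 1 | (2S,4S)-2-(3,4-dimethoxyphenyl)-5,6,7-trimethoxychroman-4-ol | COc1ccc([C@@H]2C[C@H](O)c3c(cc(OC)c(OC)c3OC)O2)cc1OC
A3 | alternative 2 | tert-butyl{[2-(3,4-dimethoxyphenyl)-4,5,6-trimethoxybenzofuran-3-yl]oxy}dimethylsilane | COc1ccc(-c2oc3cc(OC)c(OC)c(OC)c3c2O[Si](C)(C)C(C)(C)C)cc1OC
A4 | alternative 2 | tert-butyl{[1a-(3,4-dimethoxyphenyl)-4,5,6-trimethoxy-1,1a-dihydro-6bH-cyclopropa[b]benzofuran-6b-yl]oxy}dimethylsilane (cis-fused, enantiomer as in the SMILES) | COc1ccc([C@]23C[C@@]2(O[Si](C)(C)C(C)(C)C)c4c(cc(OC)c(OC)c4OC)O3)cc1OC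
A5 | alternative 3 | (S)-tert-butyl[(1-{2-[1-(3,4-dimethoxyphenyl)allyloxy]-4,5,6-trimethoxyphenyl}vinyl)oxy]dimethylsilane | COc1ccc([C@H](C=C)Oc2cc(OC)c(OC)c(OC)c2C(=C)O[Si](C)(C)C(C)(C)C)cc1OC
A6 | alternative 3 | (S)-tert-butyl{[2-(3,4-dimethoxyphenyl)-5,6,7-trimethoxy-2H-chromen-4-yl]oxy}dimethylsilane | COc1ccc([C@@H]2C=C(O[Si](C)(C)C(C)(C)C)c3c(cc(OC)c(OC)c3OC)O2)cc1OC
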